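(All runs were computed for an exercise, noise included.)

You start with no rate constants for this flask, so you build one effective constant from the two earlier runs.

the same everywhere: substrate 2.2 M; coupling partner 2.42 M (in portions, 4)

| run | precatalyst | remark | time |
|---|---|---|---|
| cedar | 55 mM | run made earlier; portions every 5.0 min |  |
| alder | 220 mM | run made earlier; portions every 5.0 min |  |
| flask | 110 mM | the portions of coupling partner follow each other after 5.0 min, the first at the start | 80 min |

- cedar (time / min: target / %, substrate / %): 8.00: 0.5, 98.6; 15.0: 0.9, 98.0; 25.0: 2.8, 96.0; 50.0: 8.4, 90.4; 90.0: 16.0, 82.1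
- alder (time / min: target / %, substrate / %): 8.00: 0.8, 95.9; 15.0: 3.3, 91.4; 25.0: 10.0, 83.9; 50.0: 25.1, 67.2; 90.0: 42.4, 50.0

(readings scatter by 0.3 percentage points)

* concentration of target at 80 min, in M
* concentration of substrate at 80 min, in M

- percentages count the substrate that a species holds: one spent catalyst counts as two
- steps thought possible: 2 catalyst intermediate A -> spent catalyst; catalyst intermediate B -> free catalyst + target; precatalyst -> free catalyst; substrate + free catalyst -> catalyst intermediate A; coupling partner + catalyst intermediate A -> catalyst intermediate B

Suppose target forms at a rate proportional to catalyst, substrate and coupling partner. Substrate is the limiting reagent, but the partner's charge is close to it, at a ratio of 1.10. With the two reagents taken as equal, the rate falls with the square of what remains. The odds, meaning target formed over the substrate charge not yet turned into target, then climb on a straight line in time.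

Test this on the readings. Between 50.0 min and 90.0 min, the odds in cedar go from 0.0917 to 0.190, and in alder from 0.335 to 0.736. Divide each rise per minute by the precatalyst charge. Cedar gives 0.0449 L mol⁻¹ min⁻¹ and alder 0.0456 L mol⁻¹ min⁻¹, across a catalyst ratio of 4.00. Their mean, 0.0452 L mol⁻¹ min⁻¹, is the odds constant: the rise of the odds per minute per unit of precatalyst charged.

Traced back, the lines reach zero odds at 12.9 min in cedar and 16.6 min in alder. This flask's charge is their geometric mean, so take a lag of 14.7 min. The odds at 80 min are then 0.325, which means 0.539 M target.

The readings at 90.0 min also show substrate missing from target, at 0.760 of the catalyst charge in alder and 0.760 in cedar. Subtracting that share as well leaves 1.58 M substrate.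

The forecast, reasoning that “The two partners are nearly equimolar, so the rate runs roughly second order”, puts target at 0.53 M (0.49 M to 0.57 M), a little under your figure, and substrate at 1.58 M (1.53 M to 1.63 M), level with yours.

The flask gives 0.538 M target and 1.58 M substrate.

    2 catalyst intermediate A → spent catalyst (k = 0.150 L mol⁻¹ min⁻¹)
    catalyst intermediate B → free catalyst + target (k = 0.440 min⁻¹)
    precatalyst → free catalyst (k = 0.100 min⁻¹)
    substrate + free catalyst → catalyst intermediate A (k = 0.140 L mol⁻¹ min⁻¹)
    coupling partner + catalyst intermediate A → catalyst intermediate B (k = 0.0950 L mol⁻¹ min⁻¹)

Put the result back in. Between 50 min and 80 min this flask's odds climb at 0.0451 L mol⁻¹ min⁻¹, level with the odds constant 0.0452 L mol⁻¹ min⁻¹. For the flask with 0.44 M precatalyst, the same constant and lag give 1.24 M target at 80 min, and that flask stores 1.20 M. The largest single effect on this flask's target is the time of reading: read at 80 min and not ten times later, target stands at 0.538 M, not 1.75 M.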